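(All runs come from a simulation on assumed constants; scatter was added.)

- The dusk run holds 3.00 times the E of the summer run at equal Q, yet at 0.53 h it has made twice the L, 63.9 mM against 32.4 mM.

| flask | E | Q | time |
|---|---|---|---|
| summer | 150 mM | 300 mM |  |
| spring | 90.0 mM | 240 mM |  |
| dusk | 450 mM | 300 mM |  |
| autumn | 50.0 mM | 99.0 mM | 3.2 h |

- summer run (time / h: [L] / mM): 0.53: 32.4; 1.1: 48.8; 1.6: 59.1; 2.1: 60.6; 2.7: 63.6; 3.2: 63.8
- spring run (time / h: [L] / mM): 0.53: 19.3; 1.1: 31.4; 1.6: 36.2; 2.1: 39.0; 2.7: 41.7; 3.2: 41.6
- dusk run (time / h: [L] / mM): 0.53: 63.9; 1.1: 91.3; 1.6: 103.9; 2.1: 109.5; 2.7: 113.9; 3.2: 116.8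

(readings scatter by 1 mM)

- Overall: E + Q -> L.
- Constant volume, constant temperature.
- A reading of a species includes what of it is bound.
- "The second partner" is Q.
- An order is taken over about fifteen percent of the charge, up and down.

- how the opening rate goes with [E] round the charge of the summer run: the exponent of the rate at two percent of E gone to L (one fixed amount of L, the same in the runs compared)
- how the opening rate goes with [Q] round the charge of the summer run: the exponent of the rate at two percent of E gone to L
- L in the autumn run at 3.2 h, as a share of the E charged

- Take the share of the last reading already reached at the first. If the rate decays exponentially, that share gives 0.748 h for the summer run, 0.850 h for the spring run and 0.669 h for the dusk run. This is the lifetime, the time in which a run's rate of forming L falls e-fold.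
- The last reading, taken as the end value, divided by the lifetime gives an estimate of the opening rate: 85.3 mM/h in the summer run, 48.9 mM/h in the spring run and 175 mM/h in the dusk run. Dusk against summer gives an order in E of 0.651. Spring against summer, with that E effect divided out, gives an order in Q of 1.00.
- By 3.2 h the summer run has lived 4.28 lifetimes, so on that exponential decay its rate stands at 0.0139 of the opening rate. The E and Q turned into L, taken through those orders, account for a factor of 0.549. A further factor of 0.0253 remains that, in this reckoning, the E and Q turned into L do not account for.
- For the autumn run, the orders scale the summer opening rate to 13.8 mM/h. The spring lifetime is longer than the dusk lifetime, so you extend that trend in E to the autumn charge, setting aside any effect of Q, and get 0.928 h. Opening rate times lifetime, over the 3.45 lifetimes to 3.2 h, gives 12.4 mM, or 24.7% of E, the limiting reagent.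
- The forecast, calling its order in Q “poorly determined”, gives 0.62 in E, 0.4 in Q (0.1 to 0.8) and 40% (31% to 49%) for the autumn run, a lower order in Q and a higher share than this reckoning.
- The flask gives 0.69 in E and 1.0 in Q round the charge of the summer run, and 32.1% of the E charged for the autumn run at 3.2 h.

    E ⇌ X, settled at all times (0.01940)
    X + Q → L (233.6 /M/h)
    2 E ⇌ E2, settled at all times (7.920 /M)
    2 E → Vy (22.46 /M/h)

- The autumn share stands 7.4 percentage points above this reckoning. Divided by the reckoned opening rate, with the autumn run taken as at its end by 3.2 h, it gives a lifetime of 1.17 h, longer than the 0.748 h of the summer run. Count lifetimes on the dusk run as well: a quarter of its E has become L at 2.44 h, which is 3.65 lifetimes, against 0.829 lifetimes in the summer run at 0.620 h.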